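**Retrosynthetic overview**

1. The target is theaflavin 3-gallate. The strategy rests on ring T, numbered as 5H-benzo[7]annulen-5-one (C5 carbonyl next to ring B, C6–OH, C7–H, C8 bearing the galloylated flavan 1, C9–H, fusion atoms C9a/C4a). The oxygen on C6 and carbon C9 stand 1,4 across C7=C8, so an ether bond C6–O–C9 turns ring T into a benzo-fused 8-oxabicyclo[3.2.1]octadienone.
2. Key disconnection: that bicycle is the adduct of a 2-benzopyrylium-4-olate (ylide C9–O–C6 with C5 and ring B, from formyl diazoketone 28 and Rh2(OAc)4) and ynone 9 (C7, C8, and C2/C3/C4 with ring A of flavan 1). Acid then reopens the bridge to the tropolone.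
3. After the cycloaddition: tropolone O-benzylation, chelation-controlled reduction of the C2 ketone, Mitsunobu closure of the flavan 1 pyran ring with inversion, MOM removal, galloylation, hydrogenolysis.
4. Before it: both aryl-lactate units come from one hydroxy ester 6 (aryl Grignard opening of methyl (R)-glycidate). Flavan 2 is built on bromophthalide 14 (thioester/boronic acid ketone synthesis, chelation-controlled reduction, Mitsunobu closure), and the phthalide is then unfolded into 28 (lactone C=O to diazoketone, lactone CH2 to CHO).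
5. Ring order: phthalide (step 7), pyran ring of flavan 2 (step 17), ring T with its oxygen bridge (step 22, bridge opened in step 23), pyran ring of flavan 1 (step 27). The A-ring phenol is carried as a triisopropylsilyl ether because it tolerates the aryl-metal and mild-base steps better than tert-butyldimethylsilyl.

Key step: step 22

Remark on the chemistry: the tropolone of ring T is a fast tautomer pair; compounds 31–38 are drawn in the C5=O/C6–O form that step 23 gives first, and the target in the tautomer of the given SMILES.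

Abbreviations: ArA = 2,4-bis(benzyloxy)-6-(triisopropylsilyloxy)phenyl; Fl2 = (2R,3R)-3,5,7-tris(benzyloxy)chroman-2-yl (benzylated flavan 2); Bn = benzyl; MOM = methoxymethyl.

**Route**

Step 1
Reactants: 1 3,5-bis(benzyloxy)phenol
Product: 2 3,5-bis(benzyloxy)-2-iodophenol
Conditions: N-iodosuccinimide (1.0 equiv), CH2Cl2, −20 → 0 °C
Reagents that add atoms: N-iodosuccinimide O=C1CCC(=O)N1I
Why: Electrophilic aromatic iodination of the phenol is expected at one of the two equivalent positions ortho to the free hydroxyl (hydrogen-bond-guided delivery in a non-polar solvent), which places iodine between OH and OBn; one equivalent at low temperature limits di-iodination and any para isomer is removed by chromatography.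

Step 2
Reactants: 2 3,5-bis(benzyloxy)-2-iodophenol
Product: 3 [3,5-bis(benzyloxy)-2-iodophenoxy]triisopropylsilane
Conditions: i-Pr3SiCl, imidazole, DMF, rt → 40 °C
Reagents that add atoms: chlorotriisopropylsilane CC(C)[Si](Cl)(C(C)C)C(C)C
Why: Imidazole-promoted silylation of the phenol gives a bulky silyl ether that should resist migration to an ortho carbanion and the mild acids and bases used later.

Step 3
Reactants: 3 [3,5-bis(benzyloxy)-2-iodophenoxy]triisopropylsilane; 4 methyl (R)-glycidate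
Product: 6 methyl (2R)-3-ArA-2-hydroxypropanoate, via arylmagnesium chloride 5 (not isolated)
Conditions: i-PrMgCl·LiCl (1.1 equiv), THF, 0 °C → rt; then CuI (10 mol%), 4 (1.2 equiv), −40 → −20 °C; aq. NH4Cl
Reagents that add atoms: none
Why: Iodine–magnesium exchange gives the aryl Grignard reagent, which under copper catalysis opens the glycidic ester at its unsubstituted carbon (SN2-type epoxide opening), so the (R) centre of 4 is carried over untouched as the carbinol of the aryl lactate.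

Step 4
Reactants: 6 methyl (2R)-3-ArA-2-hydroxypropanoate
Product: 7 methyl (2R)-3-ArA-2-(methoxymethoxy)propanoate
Conditions: MOMCl, i-Pr2NEt, CH2Cl2, 0 °C → rt
Reagents that add atoms: chloromethyl methyl ether COCCl
Why: Alkylation of the secondary alcohol with a hindered amine base gives the MOM acetal without touching the α-stereocentre, and the MOM oxygen later serves as the chelating group.

Step 5
Reactants: 7 methyl (2R)-3-ArA-2-(methoxymethoxy)propanoate
Product: 8 (2R)-3-ArA-N-methoxy-2-(methoxymethoxy)-N-methylpropanamide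
Conditions: MeNH(OMe)·HCl (1.6 equiv), i-PrMgCl (3.2 equiv), THF, −20 → 0 °C
Reagents that add atoms: N,O-dimethylhydroxylamine hydrochloride CNOC.Cl
Why: Aminolysis of the methyl ester by the magnesium amide gives the Weinreb amide at a temperature where the α-alkoxy centre is not enolised.

Step 6
Reactants: 8 (2R)-3-ArA-N-methoxy-2-(methoxymethoxy)-N-methylpropanamide
Product: 9 (4R)-5-ArA-4-(methoxymethoxy)pent-1-yn-3-one
Conditions: HC≡CMgBr (0.5 M in THF, 2.5 equiv), THF, −20 → 0 °C; inverse quench into cold 1 M HCl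
Reagents that add atoms: ethynylmagnesium bromide C#C[Mg]Br
Why: Weinreb ketone synthesis, in which the magnesium chelate stops the addition at the ketone stage and the cold acidic inverse quench protonates the released amine before it can add to the terminal ynone.

Step 7
Reactants: 10 2,3-dimethoxybenzoic acid
Product: 11 6,7-dimethoxyisobenzofuran-1(3H)-one (6,7-dimethoxyphthalide)
Conditions: 37% aq. CH2O, conc. HCl, 90 °C
Reagents that add atoms: formaldehyde C=O
Why: Blanc-type hydroxymethylation/chloromethylation should occur at C6, para to the 3-methoxy group and the only free position ortho to the acid, and the product lactonises to the phthalide.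

Step 8
Reactants: 11 6,7-dimethoxyisobenzofuran-1(3H)-one
Product: 12 6,7-dihydroxyisobenzofuran-1(3H)-one
Conditions: BBr3 (3 equiv), CH2Cl2, −78 °C → rt; then H2O
Reagents that add atoms: none
Why: Lewis-acid cleavage of both aryl methyl ethers, with the lactone left intact at or below room temperature.

Step 9
Reactants: 12 6,7-dihydroxyisobenzofuran-1(3H)-one
Product: 13 4-bromo-6,7-dihydroxyisobenzofuran-1(3H)-one
Conditions: Br2 (1.0 equiv), AcOH, rt
Reagents that add atoms: bromine BrBr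
Why: Electrophilic bromination is expected at C4, para to the C7 hydroxyl and meta to the lactone carbonyl (the orientation seen for 2,3-dihydroxybenzaldehyde), whereas C5 is deactivated by the para acyl group.

Step 10
Reactants: 13 4-bromo-6,7-dihydroxyisobenzofuran-1(3H)-one
Product: 14 6,7-bis(benzyloxy)-4-bromoisobenzofuran-1(3H)-one
Conditions: BnBr (2.4 equiv), K2CO3 (3 equiv), DMF, 60 °C
Reagents that add atoms: benzyl bromide BrCc1ccccc1
Why: Williamson etherification of both phenols, which the lactone tolerates.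

Step 11
Reactants: 14 6,7-bis(benzyloxy)-4-bromoisobenzofuran-1(3H)-one
Product: 15 [6,7-bis(benzyloxy)-1-oxo-1,3-dihydroisobenzofuran-4-yl]boronic acid
Conditions: B2(OH)4 (2 equiv), Pd(OAc)2 (3 mol%), XPhos (6 mol%), KOAc (3 equiv), EtOH, 80 °C
Reagents that add atoms: tetrahydroxydiboron OB(O)B(O)O
Why: Miyaura-type palladium-catalysed borylation gives the boronic acid directly and tolerates the lactone, which an aryl-lithium or Grignard route from this bromide would not.

Step 12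
Reactants: 6 methyl (2R)-3-ArA-2-hydroxypropanoate
Product: 16 methyl (2R)-3-ArA-2-(benzyloxy)propanoate
Conditions: BnBr (3 equiv), Ag2O (2 equiv), CH2Cl2, rt, dark
Reagents that add atoms: benzyl bromide BrCc1ccccc1
Why: Silver-oxide-promoted benzylation is a neutral Williamson variant that etherifies the α-hydroxy ester without base-induced epimerisation.

Step 13
Reactants: 16 methyl (2R)-3-ArA-2-(benzyloxy)propanoate
Product: 17 S-ethyl (2R)-3-ArA-2-(benzyloxy)propanethioate
Conditions: AlMe3 (2 equiv), EtSH (2 equiv), CH2Cl2, 0 °C → rt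
Reagents that add atoms: ethanethiol CCS
Why: Dimethylaluminium ethanethiolate formed in the flask converts the methyl ester into the thioester (aluminium-mediated transesterification) without touching the α-centre.

Step 14
Reactants: 15 [6,7-bis(benzyloxy)-1-oxo-1,3-dihydroisobenzofuran-4-yl]boronic acid; 17 S-ethyl (2R)-3-ArA-2-(benzyloxy)propanethioate
Product: 18 6,7-bis(benzyloxy)-4-[(2R)-3-ArA-2-(benzyloxy)propanoyl]isobenzofuran-1(3H)-one
Conditions: Pd2(dba)3 (2.5 mol%), tri(2-furyl)phosphine (10 mol%), Cu(O2CC4H3S) (copper thiophene-2-carboxylate, CuTC, 1.5 equiv), THF, 50 °C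
Reagents that add atoms: none
Why: Liebeskind–Srogl coupling transfers the acyl group from the thioester to the boronic acid under base-free conditions, so the aryl ketone should form without epimerising the α-benzyloxy centre and without touching the lactone.

Step 15
Reactants: 18 6,7-bis(benzyloxy)-4-[(2R)-3-ArA-2-(benzyloxy)propanoyl]isobenzofuran-1(3H)-one
Product: 19 6,7-bis(benzyloxy)-4-[(1S,2R)-3-ArA-2-(benzyloxy)-1-hydroxypropyl]isobenzofuran-1(3H)-one
Conditions: Zn(BH4)2 (Et2O solution, 1.5 equiv), CH2Cl2, −40 → −20 °C; aq. NH4Cl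
Reagents that add atoms: none
Why: Zinc bridges the ketone oxygen and the α-benzyloxy oxygen (Cram-chelate model) and hydride enters from the face opposite the arylmethyl group, which should give the 1,2-anti (1S,2R) alcohol while the lactone is inert at this temperature.

Step 16
Reactants: 19 6,7-bis(benzyloxy)-4-[(1S,2R)-3-ArA-2-(benzyloxy)-1-hydroxypropyl]isobenzofuran-1(3H)-one
Product: 20 6,7-bis(benzyloxy)-4-{(1S,2R)-2-(benzyloxy)-3-[2,4-bis(benzyloxy)-6-hydroxyphenyl]-1-hydroxypropyl}isobenzofuran-1(3H)-one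
Conditions: TBAF (1.2 equiv), AcOH (1.2 equiv), THF, 0 °C
Reagents that add atoms: none
Why: Fluoride cleaves the aryl silyl ether and acetic acid buffers the phenoxide.

Step 17
Reactants: 20 6,7-bis(benzyloxy)-4-{(1S,2R)-2-(benzyloxy)-3-[2,4-bis(benzyloxy)-6-hydroxyphenyl]-1-hydroxypropyl}isobenzofuran-1(3H)-one
Product: 21 6,7-bis(benzyloxy)-4-Fl2-isobenzofuran-1(3H)-one
Conditions: PPh3 (1.5 equiv), DIAD (1.5 equiv), THF, 0 °C → rt
Reagents that add atoms: none
Why: Mitsunobu etherification in which the phenol displaces the oxyphosphonium group of the benzylic alcohol intramolecularly (six-membered ring closure, SN2) with inversion, turning the (1S) carbinol into C2 (R) and giving the 2,3-cis flavan.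

Step 18
Reactants: 21 6,7-bis(benzyloxy)-4-Fl2-isobenzofuran-1(3H)-one
Product: 24 2,3-bis(benzyloxy)-6-[(tert-butyldiphenylsilyloxy)methyl]-5-Fl2-benzoic acid, via potassium hydroxymethyl benzoate 22 (not isolated), via silyl ester silyl ether 23 (not isolated)
Conditions: KOH (1.05 equiv), THF/MeOH/H2O, 50 °C, evaporate; t-BuPh2SiCl (2.5 equiv), imidazole (5 equiv), DMF, rt; K2CO3 (1.5 equiv), MeOH/THF/H2O, rt; citric acid to pH 5
Reagents that add atoms: potassium hydroxide [K+].[OH-]; tert-butyl(chloro)diphenylsilane CC(C)(C)[Si](Cl)(c1ccccc1)c1ccccc1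
Why: Hydroxide opens the lactone, silylation of both oxygens prevents relactonisation, and the labile silyl ester is then hydrolysed selectively to leave the silyl ether acid.

Step 19
Reactants: 24 2,3-bis(benzyloxy)-6-[(tert-butyldiphenylsilyloxy)methyl]-5-Fl2-benzoic acid
Product: 26 1-{2,3-bis(benzyloxy)-6-[(tert-butyldiphenylsilyloxy)methyl]-5-Fl2-phenyl}-2-diazoethan-1-one, via acid chloride 25 (not isolated)
Conditions: 1-chloro-N,N,2-trimethylprop-1-en-1-amine (1.3 equiv), CH2Cl2, 0 °C; then CH2N2 (4 equiv), Et2O, 0 °C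
Reagents that add atoms: diazomethane C=[N+]=[N-]
Why: The neutral chloroenamine makes the acid chloride without free HCl and diazomethane is then acylated (first stage of an Arndt–Eistert sequence, a second equivalent taking up the HCl), while the bulky silyl ether keeps the ortho oxygen from closing back to the phthalide.

Step 20
Reactants: 26 1-{2,3-bis(benzyloxy)-6-[(tert-butyldiphenylsilyloxy)methyl]-5-Fl2-phenyl}-2-diazoethan-1-one
Product: 27 1-[2,3-bis(benzyloxy)-6-(hydroxymethyl)-5-Fl2-phenyl]-2-diazoethan-1-one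
Conditions: TBAF (1.5 equiv), AcOH (1.5 equiv), THF, 0 °C → rt
Reagents that add atoms: none
Why: Buffered fluoride removes the silyl group from the primary benzylic alcohol under conditions that an acceptor diazoketone tolerates.

Step 21
Reactants: 27 1-[2,3-bis(benzyloxy)-6-(hydroxymethyl)-5-Fl2-phenyl]-2-diazoethan-1-one
Product: 28 3,4-bis(benzyloxy)-2-(diazoacetyl)-6-Fl2-benzaldehyde
Conditions: activated MnO2 (15 equiv), CH2Cl2, rt
Reagents that add atoms: none
Why: MnO2 oxidises the benzylic alcohol to the aldehyde and leaves the diazo group alone.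

Step 22
Reactants: 28 3,4-bis(benzyloxy)-2-(diazoacetyl)-6-Fl2-benzaldehyde; 9 (4R)-5-ArA-4-(methoxymethoxy)pent-1-yn-3-one
Product: 30 3,4-bis(benzyloxy)-8-[(2R)-3-ArA-2-(methoxymethoxy)propanoyl]-1-Fl2-6,9-dihydro-5H-6,9-epoxybenzo[7]annulen-5-one (both bridgehead epimers), via 2-benzopyrylium-4-olate 29 (not isolated)
Conditions: Rh2(OAc)4 (2 mol%), 9 (1.5 equiv), CH2Cl2, rt, 28 added over 3 h
Reagents that add atoms: none
Why: Rh2(OAc)4 should take N2 from 28 to give a rhodium carbenoid that the neighbouring formyl oxygen captures (six-membered ring closure, oxygen onto the carbenoid carbon) to give the aromatic ylide 29, which adds ynone 9 across its two ylide carbons C6 and C9 in a concerted cycloaddition, the reaction type known for rhodium-generated carbonyl ylides and oxidopyrylium species with alkynes. Bonds C9–C8 and C6–C7 form together, so the seven-membered carbocycle and the five-membered oxygen-bridged ring close in one intermolecular suprafacial event. The only new stereocentres are the bridgeheads C6 and C9; the bridge fixes them cis to each other, their sense relative to the existing centres is not controlled and need not be, because both are erased in step 23. The step needs regioselectivity (unsubstituted alkyne carbon to C6): C6 is the enolate-like nucleophilic terminus with the largest HOMO coefficient and the terminal ynone carbon carries the largest LUMO coefficient, while the acyl-bearing carbon pairs with the oxocarbenium-like C9. It also needs the carbenoid to choose the aldehyde oxygen over the ortho benzyloxy oxygen, for which the aromatic stabilisation of 29 and slow addition of 28 to catalyst and excess 9 are relied on.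

Step 23
Reactants: 30 3,4-bis(benzyloxy)-8-[(2R)-3-ArA-2-(methoxymethoxy)propanoyl]-1-Fl2-6,9-dihydro-5H-6,9-epoxybenzo[7]annulen-5-one
Product: 31 3,4-bis(benzyloxy)-6-hydroxy-8-[(2R)-3-ArA-2-(methoxymethoxy)propanoyl]-1-Fl2-5H-benzo[7]annulen-5-one
Conditions: camphorsulfonic acid (0.5 equiv), CH2Cl2, 0 °C → rt
Reagents that add atoms: none
Why: Protonation of the bridging oxygen lets the C9–O bond ionise (C9 is benzylic, allylic and para to the C3 benzyloxy group) and loss of the C6 proton gives the aromatic hydroxytropone, so both bridgehead epimers converge, while an anhydrous sulfonic acid without added nucleophile should spare the MOM acetal and the silyl ether.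

Step 24
Reactants: 31 3,4-bis(benzyloxy)-6-hydroxy-8-[(2R)-3-ArA-2-(methoxymethoxy)propanoyl]-1-Fl2-5H-benzo[7]annulen-5-one
Product: 32 3,4,6-tris(benzyloxy)-8-[(2R)-3-ArA-2-(methoxymethoxy)propanoyl]-1-Fl2-5H-benzo[7]annulen-5-one
Conditions: BnBr (2 equiv), Ag2O (1.5 equiv), CH2Cl2, rt, dark
Reagents that add atoms: benzyl bromide BrCc1ccccc1
Why: O-alkylation of the acidic tropolone hydroxyl as its silver salt under neutral conditions (no enolisation of the α-alkoxy ketone) is expected mainly at the C6 oxygen, away from the peri benzyloxy group on C4, and any C5-O isomer would converge in step 30.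

Step 25
Reactants: 32 3,4,6-tris(benzyloxy)-8-[(2R)-3-ArA-2-(methoxymethoxy)propanoyl]-1-Fl2-5H-benzo[7]annulen-5-one
Product: 33 3,4,6-tris(benzyloxy)-8-[(1S,2R)-3-ArA-1-hydroxy-2-(methoxymethoxy)propyl]-1-Fl2-5H-benzo[7]annulen-5-one
Conditions: Zn(BH4)2 (Et2O solution, 1.5 equiv), CH2Cl2, −78 → −40 °C; aq. NH4Cl
Reagents that add atoms: none
Why: Chelation-controlled reduction as in step 15, with zinc held between the ketone and MOM oxygens directing hydride to the face opposite the arylmethyl group to give the (1S,2R) anti alcohol, the chelate-activated ketone being expected to react faster than the vinylogous-ester-like benzyloxytropone at low temperature.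

Step 26
Reactants: 33 3,4,6-tris(benzyloxy)-8-[(1S,2R)-3-ArA-1-hydroxy-2-(methoxymethoxy)propyl]-1-Fl2-5H-benzo[7]annulen-5-one
Product: 34 3,4,6-tris(benzyloxy)-8-{(1S,2R)-3-[2,4-bis(benzyloxy)-6-hydroxyphenyl]-1-hydroxy-2-(methoxymethoxy)propyl}-1-Fl2-5H-benzo[7]annulen-5-one
Conditions: TBAF (1.2 equiv), AcOH (1.2 equiv), THF, 0 °C
Reagents that add atoms: none
Why: Buffered fluoride cleaves the aryl silyl ether and leaves the benzyl ethers, the MOM acetal and the tropone untouched.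

Step 27
Reactants: 34 3,4,6-tris(benzyloxy)-8-{(1S,2R)-3-[2,4-bis(benzyloxy)-6-hydroxyphenyl]-1-hydroxy-2-(methoxymethoxy)propyl}-1-Fl2-5H-benzo[7]annulen-5-one
Product: 35 3,4,6-tris(benzyloxy)-8-[(2R,3R)-5,7-bis(benzyloxy)-3-(methoxymethoxy)chroman-2-yl]-1-Fl2-5H-benzo[7]annulen-5-one
Conditions: PPh3 (2 equiv), DIAD (2 equiv), THF, 0 °C → rt
Reagents that add atoms: none
Why: Mitsunobu closure as in step 17, an intramolecular SN2 displacement by the phenol with inversion at the carbinol that sets C2 as (R), cis to the C3 MOM ether, the electron-poor tropone ring disfavouring ionisation and so favouring clean inversion.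

Step 28
Reactants: 35 3,4,6-tris(benzyloxy)-8-[(2R,3R)-5,7-bis(benzyloxy)-3-(methoxymethoxy)chroman-2-yl]-1-Fl2-5H-benzo[7]annulen-5-one
Product: 36 3,4,6-tris(benzyloxy)-8-[(2R,3R)-5,7-bis(benzyloxy)-3-hydroxychroman-2-yl]-1-Fl2-5H-benzo[7]annulen-5-one
Conditions: 3 M aq. HCl, MeOH/THF, 40 °C
Reagents that add atoms: none
Why: Acid-catalysed acetal exchange removes the MOM group under conditions mild enough that the benzyl ethers should survive (a tropolone benzyl ether that is partly lost can be put back as in step 24).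

Step 29
Reactants: 36 3,4,6-tris(benzyloxy)-8-[(2R,3R)-5,7-bis(benzyloxy)-3-hydroxychroman-2-yl]-1-Fl2-5H-benzo[7]annulen-5-one; 37 3,4,5-tris(benzyloxy)benzoic acid
Product: 38 (2R,3R)-5,7-bis(benzyloxy)-2-[3,4,6-tris(benzyloxy)-5-oxo-1-Fl2-5H-benzo[7]annulen-8-yl]chroman-3-yl 3,4,5-tris(benzyloxy)benzoate
Conditions: DCC (1.5 equiv), DMAP (0.3 equiv), CH2Cl2, rt
Reagents that add atoms: none
Why: Steglich esterification of the axial C3 hydroxyl, the only free hydroxyl in 36, with retention at C3.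

Step 30
Reactants: 38 (2R,3R)-5,7-bis(benzyloxy)-2-[3,4,6-tris(benzyloxy)-5-oxo-1-Fl2-5H-benzo[7]annulen-8-yl]chroman-3-yl 3,4,5-tris(benzyloxy)benzoate
Product: 39 theaflavin 3-gallate (target)
Conditions: H2 (1 atm), Pd(OH)2/C (20 wt%), THF/MeOH (1:1), rt
Reagents that add atoms: none
Why: Hydrogenolysis of all eleven benzyl ethers (nine aryl, one alkyl, one tropolone) under neutral conditions should free the phenols, the flavan 2 alcohol and the tropolone without touching the gallate ester or the four stereocentres.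

**Compound list**

1 | 3,5-bis(benzyloxy)phenol | Oc1cc(OCc2ccccc2)cc(OCc2ccccc2)c1 | starting material
2 | 3,5-bis(benzyloxy)-2-iodophenol | Oc1cc(OCc2ccccc2)cc(OCc2ccccc2)c1I | intermediate
3 | [3,5-bis(benzyloxy)-2-iodophenoxy]triisopropylsilane | CC(C)[Si](Oc1cc(OCc2ccccc2)cc(OCc2ccccc2)c1I)(C(C)C)C(C)C | intermediate
4 | methyl (R)-glycidate | COC(=O)[C@H]1CO1 | starting material
5 | ArA-magnesium chloride (LiCl complex, not isolated) | CC(C)[Si](Oc1cc(OCc2ccccc2)cc(OCc2ccccc2)c1[Mg]Cl)(C(C)C)C(C)C | intermediate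
6 | methyl (2R)-3-ArA-2-hydroxypropanoate | COC(=O)[C@H](O)Cc1c(O[Si](C(C)C)(C(C)C)C(C)C)cc(OCc2ccccc2)cc1OCc1ccccc1 | intermediate
7 | methyl (2R)-3-ArA-2-(methoxymethoxy)propanoate | COC(=O)[C@H](OCOC)Cc1c(O[Si](C(C)C)(C(C)C)C(C)C)cc(OCc2ccccc2)cc1OCc1ccccc1 | intermediate
8 | (2R)-3-ArA-N-methoxy-2-(methoxymethoxy)-N-methylpropanamide | CON(C)C(=O)[C@H](OCOC)Cc1c(O[Si](C(C)C)(C(C)C)C(C)C)cc(OCc2ccccc2)cc1OCc1ccccc1 | intermediate
9 | (4R)-5-ArA-4-(methoxymethoxy)pent-1-yn-3-one | C#CC(=O)[C@H](OCOC)Cc1c(O[Si](C(C)C)(C(C)C)C(C)C)cc(OCc2ccccc2)cc1OCc1ccccc1 | intermediate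
10 | 2,3-dimethoxybenzoic acid | COc1cccc(C(=O)O)c1OC | starting material
11 | 6,7-dimethoxyisobenzofuran-1(3H)-one | COc1ccc2c(c1OC)C(=O)OC2 | intermediate
12 | 6,7-dihydroxyisobenzofuran-1(3H)-one | Oc1ccc2c(c1O)C(=O)OC2 | intermediate
13 | 4-bromo-6,7-dihydroxyisobenzofuran-1(3H)-one | Oc1cc(Br)c2c(c1O)C(=O)OC2 | intermediate
14 | 6,7-bis(benzyloxy)-4-bromoisobenzofuran-1(3H)-one | O=C1OCc2c(Br)cc(OCc3ccccc3)c(OCc3ccccc3)c21 | intermediate
15 | [6,7-bis(benzyloxy)-1-oxo-1,3-dihydroisobenzofuran-4-yl]boronic acid | O=C1OCc2c(B(O)O)cc(OCc3ccccc3)c(OCc3ccccc3)c21 | intermediate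
16 | methyl (2R)-3-ArA-2-(benzyloxy)propanoate | COC(=O)[C@H](OCc1ccccc1)Cc1c(O[Si](C(C)C)(C(C)C)C(C)C)cc(OCc2ccccc2)cc1OCc1ccccc1 | intermediate
17 | S-ethyl (2R)-3-ArA-2-(benzyloxy)propanethioate | CCSC(=O)[C@H](OCc1ccccc1)Cc1c(O[Si](C(C)C)(C(C)C)C(C)C)cc(OCc2ccccc2)cc1OCc1ccccc1 | intermediate
18 | 6,7-bis(benzyloxy)-4-[(2R)-3-ArA-2-(benzyloxy)propanoyl]isobenzofuran-1(3H)-one | O=C1OCc2c(C(=O)[C@H](OCc3ccccc3)Cc3c(O[Si](C(C)C)(C(C)C)C(C)C)cc(OCc4ccccc4)cc3OCc3ccccc3)cc(OCc3ccccc3)c(OCc3ccccc3)c21 | intermediate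
19 | 6,7-bis(benzyloxy)-4-[(1S,2R)-3-ArA-2-(benzyloxy)-1-hydroxypropyl]isobenzofuran-1(3H)-one | O=C1OCc2c([C@H](O)[C@H](OCc3ccccc3)Cc3c(O[Si](C(C)C)(C(C)C)C(C)C)cc(OCc4ccccc4)cc3OCc3ccccc3)cc(OCc3ccccc3)c(OCc3ccccc3)c21 | intermediate
20 | 6,7-bis(benzyloxy)-4-{(1S,2R)-2-(benzyloxy)-3-[2,4-bis(benzyloxy)-6-hydroxyphenyl]-1-hydroxypropyl}isobenzofuran-1(3H)-one | O=C1OCc2c([C@H](O)[C@H](OCc3ccccc3)Cc3c(O)cc(OCc4ccccc4)cc3OCc3ccccc3)cc(OCc3ccccc3)c(OCc3ccccc3)c21 | intermediate
21 | 6,7-bis(benzyloxy)-4-Fl2-isobenzofuran-1(3H)-one | O=C1OCc2c([C@H]3Oc4cc(OCc5ccccc5)cc(OCc5ccccc5)c4C[C@H]3OCc3ccccc3)cc(OCc3ccccc3)c(OCc3ccccc3)c21 | intermediate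
22 | potassium 2,3-bis(benzyloxy)-6-(hydroxymethyl)-5-Fl2-benzoate (not isolated) | [K+].[O-]C(=O)c1c(OCc2ccccc2)c(OCc2ccccc2)cc([C@H]3Oc4cc(OCc5ccccc5)cc(OCc5ccccc5)c4C[C@H]3OCc3ccccc3)c1CO | intermediate
23 | tert-butyldiphenylsilyl 2,3-bis(benzyloxy)-6-[(tert-butyldiphenylsilyloxy)methyl]-5-Fl2-benzoate (not isolated) | CC(C)(C)[Si](OC(=O)c1c(OCc2ccccc2)c(OCc2ccccc2)cc([C@H]3Oc4cc(OCc5ccccc5)cc(OCc5ccccc5)c4C[C@H]3OCc3ccccc3)c1CO[Si](c1ccccc1)(c1ccccc1)C(C)(C)C)(c1ccccc1)c1ccccc1 | intermediate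
24 | 2,3-bis(benzyloxy)-6-[(tert-butyldiphenylsilyloxy)methyl]-5-Fl2-benzoic acid | OC(=O)c1c(OCc2ccccc2)c(OCc2ccccc2)cc([C@H]3Oc4cc(OCc5ccccc5)cc(OCc5ccccc5)c4C[C@H]3OCc3ccccc3)c1CO[Si](c1ccccc1)(c1ccccc1)C(C)(C)C | intermediate
25 | 2,3-bis(benzyloxy)-6-[(tert-butyldiphenylsilyloxy)methyl]-5-Fl2-benzoyl chloride (not isolated) | ClC(=O)c1c(OCc2ccccc2)c(OCc2ccccc2)cc([C@H]3Oc4cc(OCc5ccccc5)cc(OCc5ccccc5)c4C[C@H]3OCc3ccccc3)c1CO[Si](c1ccccc1)(c1ccccc1)C(C)(C)C | intermediate
26 | 1-{2,3-bis(benzyloxy)-6-[(tert-butyldiphenylsilyloxy)methyl]-5-Fl2-phenyl}-2-diazoethan-1-one | [N-]=[N+]=CC(=O)c1c(OCc2ccccc2)c(OCc2ccccc2)cc([C@H]3Oc4cc(OCc5ccccc5)cc(OCc5ccccc5)c4C[C@H]3OCc3ccccc3)c1CO[Si](c1ccccc1)(c1ccccc1)C(C)(C)C | intermediate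
27 | 1-[2,3-bis(benzyloxy)-6-(hydroxymethyl)-5-Fl2-phenyl]-2-diazoethan-1-one | [N-]=[N+]=CC(=O)c1c(OCc2ccccc2)c(OCc2ccccc2)cc([C@H]3Oc4cc(OCc5ccccc5)cc(OCc5ccccc5)c4C[C@H]3OCc3ccccc3)c1CO | intermediate
28 | 3,4-bis(benzyloxy)-2-(diazoacetyl)-6-Fl2-benzaldehyde | [N-]=[N+]=CC(=O)c1c(OCc2ccccc2)c(OCc2ccccc2)cc([C@H]3Oc4cc(OCc5ccccc5)cc(OCc5ccccc5)c4C[C@H]3OCc3ccccc3)c1C=O | intermediate
29 | 5,6-bis(benzyloxy)-8-Fl2-2-benzopyrylium-4-olate (not isolated) | [O-]C1=C[O+]=Cc2c([C@H]3Oc4cc(OCc5ccccc5)cc(OCc5ccccc5)c4C[C@H]3OCc3ccccc3)cc(OCc3ccccc3)c(OCc3ccccc3)c21 | intermediate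
30 | 3,4-bis(benzyloxy)-8-[(2R)-3-ArA-2-(methoxymethoxy)propanoyl]-1-Fl2-6,9-dihydro-5H-6,9-epoxybenzo[7]annulen-5-one (bridgeheads C6/C9 cis, both epimers) | O=C1C2OC(c3c1c(OCc1ccccc1)c(OCc1ccccc1)cc3[C@H]1Oc3cc(OCc4ccccc4)cc(OCc4ccccc4)c3C[C@H]1OCc1ccccc1)C(C(=O)[C@H](OCOC)Cc1c(O[Si](C(C)C)(C(C)C)C(C)C)cc(OCc3ccccc3)cc1OCc1ccccc1)=C2 | intermediate
31 | 3,4-bis(benzyloxy)-6-hydroxy-8-[(2R)-3-ArA-2-(methoxymethoxy)propanoyl]-1-Fl2-5H-benzo[7]annulen-5-one | O=C([C@H](OCOC)Cc1c(O[Si](C(C)C)(C(C)C)C(C)C)cc(OCc2ccccc2)cc1OCc1ccccc1)c1cc(O)c(=O)c2c(OCc3ccccc3)c(OCc3ccccc3)cc([C@H]3Oc4cc(OCc5ccccc5)cc(OCc5ccccc5)c4C[C@H]3OCc3ccccc3)c2c1 | intermediate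
32 | 3,4,6-tris(benzyloxy)-8-[(2R)-3-ArA-2-(methoxymethoxy)propanoyl]-1-Fl2-5H-benzo[7]annulen-5-one | O=C([C@H](OCOC)Cc1c(O[Si](C(C)C)(C(C)C)C(C)C)cc(OCc2ccccc2)cc1OCc1ccccc1)c1cc(OCc2ccccc2)c(=O)c2c(OCc3ccccc3)c(OCc3ccccc3)cc([C@H]3Oc4cc(OCc5ccccc5)cc(OCc5ccccc5)c4C[C@H]3OCc3ccccc3)c2c1 | intermediate
33 | 3,4,6-tris(benzyloxy)-8-[(1S,2R)-3-ArA-1-hydroxy-2-(methoxymethoxy)propyl]-1-Fl2-5H-benzo[7]annulen-5-one | O[C@H]([C@H](OCOC)Cc1c(O[Si](C(C)C)(C(C)C)C(C)C)cc(OCc2ccccc2)cc1OCc1ccccc1)c1cc(OCc2ccccc2)c(=O)c2c(OCc3ccccc3)c(OCc3ccccc3)cc([C@H]3Oc4cc(OCc5ccccc5)cc(OCc5ccccc5)c4C[C@H]3OCc3ccccc3)c2c1 | intermediate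
34 | 3,4,6-tris(benzyloxy)-8-{(1S,2R)-3-[2,4-bis(benzyloxy)-6-hydroxyphenyl]-1-hydroxy-2-(methoxymethoxy)propyl}-1-Fl2-5H-benzo[7]annulen-5-one | O[C@H]([C@H](OCOC)Cc1c(O)cc(OCc2ccccc2)cc1OCc1ccccc1)c1cc(OCc2ccccc2)c(=O)c2c(OCc3ccccc3)c(OCc3ccccc3)cc([C@H]3Oc4cc(OCc5ccccc5)cc(OCc5ccccc5)c4C[C@H]3OCc3ccccc3)c2c1 | intermediate
35 | 3,4,6-tris(benzyloxy)-8-[(2R,3R)-5,7-bis(benzyloxy)-3-(methoxymethoxy)chroman-2-yl]-1-Fl2-5H-benzo[7]annulen-5-one | COCO[C@@H]1Cc2c(OCc3ccccc3)cc(OCc3ccccc3)cc2O[C@@H]1c1cc(OCc2ccccc2)c(=O)c2c(OCc3ccccc3)c(OCc3ccccc3)cc([C@H]3Oc4cc(OCc5ccccc5)cc(OCc5ccccc5)c4C[C@H]3OCc3ccccc3)c2c1 | intermediate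
36 | 3,4,6-tris(benzyloxy)-8-[(2R,3R)-5,7-bis(benzyloxy)-3-hydroxychroman-2-yl]-1-Fl2-5H-benzo[7]annulen-5-one | O[C@@H]1Cc2c(OCc3ccccc3)cc(OCc3ccccc3)cc2O[C@@H]1c1cc(OCc2ccccc2)c(=O)c2c(OCc3ccccc3)c(OCc3ccccc3)cc([C@H]3Oc4cc(OCc5ccccc5)cc(OCc5ccccc5)c4C[C@H]3OCc3ccccc3)c2c1 | intermediate
37 | 3,4,5-tris(benzyloxy)benzoic acid | O=C(O)c1cc(OCc2ccccc2)c(OCc2ccccc2)c(OCc2ccccc2)c1 | starting material
38 | (2R,3R)-5,7-bis(benzyloxy)-2-[3,4,6-tris(benzyloxy)-5-oxo-1-Fl2-5H-benzo[7]annulen-8-yl]chroman-3-yl 3,4,5-tris(benzyloxy)benzoate | O=C(O[C@@H]1Cc2c(OCc3ccccc3)cc(OCc3ccccc3)cc2O[C@@H]1c1cc(OCc2ccccc2)c(=O)c2c(OCc3ccccc3)c(OCc3ccccc3)cc([C@H]3Oc4cc(OCc5ccccc5)cc(OCc5ccccc5)c4C[C@H]3OCc3ccccc3)c2c1)c1cc(OCc2ccccc2)c(OCc2ccccc2)c(OCc2ccccc2)c1 | intermediate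
39 | theaflavin 3-gallate (CNP0488827.1) | O=C(O[C@@H]1Cc2c(O)cc(O)cc2O[C@@H]1c1cc(=O)c(O)c2c(O)c(O)cc([C@H]3Oc4cc(O)cc(O)c4C[C@H]3O)c2c1)c1cc(O)c(O)c(O)c1 | target

**Step count and risks**

Total step count: 30. Longest linear sequence: 22 steps (steps 7–11, then 14–30; the chain through steps 1–3, 12 and 13 is equally long).

Three steps most likely to fail:

1. Step 22. The rhodium carbenoid may be intercepted by the ortho benzyloxy oxygen (oxonium ylide, then benzyl shift) instead of the formyl oxygen, or the ylide may dimerise before it meets the ynone. The fallback makes the same ylide without a carbenoid and sets out from 28. Warming 28 in acetic acid (60 °C) should replace N2 by acetate through protonation of the diazo carbon, giving the acetoxymethyl ketone F1. K2CO3 in MeOH at 0 °C removes the acetate and the hydroxy ketone closes onto the neighbouring aldehyde to give the lactol 1-hydroxyisochroman-4-one F2. Ac2O, pyridine and DMAP give the anomeric acetate F3. F3, ynone 9 (2 equiv) and Et3N in MeCN at 40–60 °C should lose acetic acid by base-induced 1,3-elimination across the ring oxygen (the acetoxypyranone route to oxidopyrylium ylides) to give ylide 29 and hence 30, where the route is rejoined. This fallback addresses carbenoid chemoselectivity only; it would not correct a regiochemical problem.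

2. Step 25. Hydride may also attack the benzyloxytropone ring, or the tropone carbonyl may compete for zinc and erode facial selectivity. The fallback reverses the order of protection and reduction and sets out from 31. Excess Zn(BH4)2 (CH2Cl2/Et2O, −78 → −30 °C) first deprotonates the tropolone to its zinc tropolonate, an anion that should resist hydride, while the α-MOM-oxy ketone is still reduced through the chelate. This gives the anti alcohol with a free tropolone hydroxyl F4. Benzylation of only the acidic tropolone hydroxyl (BnBr, K2CO3, acetone, rt) then rejoins the route at 33.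

3. Step 27. The oxyphosphonium ion next to the tropone ring may eliminate toward the C3 hydrogen or react sluggishly, so that closure is incomplete or stereochemically leaky. The fallback separates activation from displacement and sets out from 33, in which the phenol is still silylated. MsCl and Et3N in CH2Cl2 at −20 °C give the methanesulfonate F5. TBAF in THF at 0 °C then releases the phenoxide, which displaces the sulfonate intramolecularly with inversion (Williamson closure) and gives 35 directly.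

**Further compounds**

F1 | step 22 | 2-(acetoxyacetyl)-3,4-bis(benzyloxy)-6-Fl2-benzaldehyde | CC(=O)OCC(=O)c1c(OCc2ccccc2)c(OCc2ccccc2)cc([C@H]3Oc4cc(OCc5ccccc5)cc(OCc5ccccc5)c4C[C@H]3OCc3ccccc3)c1C=O
F2 | step 22 | 5,6-bis(benzyloxy)-1-hydroxy-8-Fl2-isochroman-4-one (lactol, both C1 epimers) | OC1OCC(=O)c2c(OCc3ccccc3)c(OCc3ccccc3)cc([C@H]3Oc4cc(OCc5ccccc5)cc(OCc5ccccc5)c4C[C@H]3OCc3ccccc3)c21
F3 | step 22 | 5,6-bis(benzyloxy)-4-oxo-8-Fl2-isochroman-1-yl acetate (both C1 epimers) | CC(=O)OC1OCC(=O)c2c(OCc3ccccc3)c(OCc3ccccc3)cc([C@H]3Oc4cc(OCc5ccccc5)cc(OCc5ccccc5)c4C[C@H]3OCc3ccccc3)c21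
F4 | step 25 | 3,4-bis(benzyloxy)-6-hydroxy-8-[(1S,2R)-3-ArA-1-hydroxy-2-(methoxymethoxy)propyl]-1-Fl2-5H-benzo[7]annulen-5-one | O[C@H]([C@H](OCOC)Cc1c(O[Si](C(C)C)(C(C)C)C(C)C)cc(OCc2ccccc2)cc1OCc1ccccc1)c1cc(O)c(=O)c2c(OCc3ccccc3)c(OCc3ccccc3)cc([C@H]3Oc4cc(OCc5ccccc5)cc(OCc5ccccc5)c4C[C@H]3OCc3ccccc3)c2c1
F5 | step 27 | (1S,2R)-3-ArA-2-(methoxymethoxy)-1-[3,4,6-tris(benzyloxy)-5-oxo-1-Fl2-5H-benzo[7]annulen-8-yl]propyl methanesulfonate | CS(=O)(=O)O[C@H]([C@H](OCOC)Cc1c(O[Si](C(C)C)(C(C)C)C(C)C)cc(OCc2ccccc2)cc1OCc1ccccc1)c1cc(OCc2ccccc2)c(=O)c2c(OCc3ccccc3)c(OCc3ccccc3)cc([C@H]3Oc4cc(OCc5ccccc5)cc(OCc5ccccc5)c4C[C@H]3OCc3ccccc3)c2c1
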